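**Retrosynthetic overview**

1. The last skeletal bond is C4 (upper unit)–C6 (lower unit), made by AgBF4-promoted Friedel–Crafts coupling of an upper 4-benzylsulfanyl flavan with the lower flavan-3,4-diol 3-benzyl ether; hydrogenolysis of eight benzyl ethers ends the route.
2. The lower flavan nucleus is made by closing pyran ring C onto ring A in one annulation that forms O1–C8a and C4a–C4, from a 1-bromo-2-fluoro-3,4-dioxygenated benzene and a syn glycolate-aldol Weinreb amide, with C3 equilibrated to trans in the same flask. The C2-epimeric upper unit comes from the enantiomeric aldol adduct through the same two bonds in two steps (arylmagnesium acylation, then SNAr closure with one equivalent of base), so that the kinetic 2,3-cis ketone is kept.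
3. Enabling feature: on ring A the ether carbon C8a is ortho to the C4-bearing carbon C4a and next to the oxygenated C8, and C4 is a carbinol that can pass through the ketone level. Fluorine at C8a therefore stands in for O1, tolerates a carbanion at C4a, and is displaced once the new C4 carbonyl activates it.
4. Ring order: ring C of the lower unit (step 6), ring C of the upper unit (step 12), then the interflavanyl bond (step 15); rings A and B are bought.

Key step: step 6

Remark: the target is read as a 4β→6 dimer with upper unit (2R,3R,4S) and lower unit (2S,3R,4R); 3-fluorocatechol, both enantiomers of 4-benzyl-1,3-oxazolidin-2-one, (benzyloxy)acetyl chloride and 4-(benzyloxy)benzaldehyde are taken as commercial, as is 1,2,3-tris(benzyloxy)benzene, which is used only in a fallback.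

**Route**

Step 1
Reactants: 1 3-fluorobenzene-1,2-diol
Product: 2 1,2-bis(benzyloxy)-3-fluorobenzene
Conditions: BnBr, K2CO3, DMF, 60 °C
Reagents that add atoms: benzyl bromide BrCc1ccccc1
Why: Williamson ether synthesis on both phenoxides, benzyl being chosen because it survives organolithium and organomagnesium reagents and hydrides and leaves in the final hydrogenolysis.

Step 2
Reactants: 2 1,2-bis(benzyloxy)-3-fluorobenzene
Product: 3 1,2-bis(benzyloxy)-4-bromo-3-fluorobenzene
Conditions: NBS, MeCN, 0 → 23 °C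
Reagents that add atoms: N-bromosuccinimide O=C1CCC(=O)N1Br
Why: Electrophilic aromatic bromination, expected para to the unhindered 1-benzyloxy group (ortho to fluorine) because the benzyloxy group flanked by F and OBn is twisted out of conjugation, as in the bromination of 3-fluoroanisole.

Step 3
Reactants: 4 (R)-4-benzyl-1,3-oxazolidin-2-one; 5 (benzyloxy)acetyl chloride
Product: 7 (R)-4-benzyl-3-[(benzyloxy)acetyl]-1,3-oxazolidin-2-one, via N-lithio (R)-oxazolidinone 6 (not isolated)
Conditions: n-BuLi, THF, –78 °C; then 5, –78 → 0 °C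
Reagents that add atoms: none
Why: N-acylation of the lithiated oxazolidinone by the acid chloride, the standard entry to Evans glycolate imides.

Step 4
Reactants: 7 (R)-4-benzyl-3-[(benzyloxy)acetyl]-1,3-oxazolidin-2-one; 8 4-(benzyloxy)benzaldehyde
Product: 10 (R)-4-benzyl-3-[(2R,3S)-2-(benzyloxy)-3-[4-(benzyloxy)phenyl]-3-hydroxypropanoyl]-1,3-oxazolidin-2-one, via Z-dibutylboron enolate 9 (not isolated)
Conditions: Bu2BOTf, Et3N, CH2Cl2, 0 °C; 8, –78 → 0 °C; pH 7 buffer, MeOH, H2O2
Reagents that add atoms: none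
Why: Evans syn aldol reaction in which the Z-boron enolate reacts through a chair Zimmerman–Traxler transition state on the face away from the auxiliary benzyl group, setting C2 (R) and C3 (S) of the side chain, the future C3 and C2 of the lower flavan unit.

Step 5
Reactants: 10 (R)-4-benzyl-3-[(2R,3S)-2-(benzyloxy)-3-[4-(benzyloxy)phenyl]-3-hydroxypropanoyl]-1,3-oxazolidin-2-one
Product: 11 (2R,3S)-2-(benzyloxy)-3-[4-(benzyloxy)phenyl]-3-hydroxy-N-methoxy-N-methylpropanamide
Conditions: AlMe3, MeNHOMe·HCl, CH2Cl2, –20 → 0 °C; aq HCl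
Reagents that add atoms: N,O-dimethylhydroxylamine hydrochloride Cl.CNOC
Why: Aluminium amide transamidation of the imide to the Weinreb amide, assisted by the free β-hydroxyl, which touches no stereocentre and releases the auxiliary.

Step 6
Reactants: 3 1,2-bis(benzyloxy)-4-bromo-3-fluorobenzene; 11 (2R,3S)-2-(benzyloxy)-3-[4-(benzyloxy)phenyl]-3-hydroxy-N-methoxy-N-methylpropanamide
Product: 17 (2S,3S)-3,7,8-tris(benzyloxy)-2-[4-(benzyloxy)phenyl]chroman-4-one, via aryllithium 12 (not isolated), via amide lithium alkoxide 13 (not isolated), via dilithium tetrahedral adduct 14 (not isolated), via fluoroaryl ketone lithium alkoxide 15 (not isolated), via cis-chromanone 16 (not isolated)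
Conditions: 3 (2.1 equiv), n-BuLi (2.1 equiv), THF, –78 °C; add 11, –78 °C; t-BuOH (1.2 equiv), DMPU, –78 → 23 °C; aq NH4Cl
Reagents that add atoms: none
Why: Bromine–lithium exchange gives aryllithium 12, in which fluorine holds the place of O1 at C8a while the carbanion sits on the neighbouring C4a; one equivalent of 12 deprotonates the hydroxyl of 11 to alkoxide 13, a second acylates the Weinreb amide (C4a–C4 bond) to the chelated adduct 14, and tert-butanol releases ketone 15, whose new C4 carbonyl is ortho to the C–F bond. The lithium alkoxide at O1 then displaces fluoride by addition–elimination (SNAr) through a Meisenheimer anion stabilised by the C4 carbonyl, which closes the six-membered pyran ring C in the 6-endo-trig mode (conjugate addition of O1 to the C8a=C4a–C4=O unit, then loss of fluoride) and forms the O1–C8a bond. The closest known reactions are the Weinreb ketone synthesis with aryllithiums and the alkoxide SNAr closure of 2-fluorophenyl β-hydroxy ketones to chroman-4-ones. No stereocentre is created in the two bond-forming events: C2 is carried over from the aldol adduct with retention because oxygen, not carbon, is the nucleophile, and C3 of the first-formed cis ketone 16 should be equilibrated by the lithium tert-butoxide left in the flask to the diequatorial 2,3-trans ketone 17 (thermodynamic control). Regiochemistry is fixed by the positions of Br and F in 3, mono-addition is secured by the stable adduct 14, and the step needs the SNAr closure to outrun retro-aldol cleavage of 15, which the ortho-carbonyl activation, the six-membered transition state and the DMPU cosolvent are meant to secure.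

Step 7
Reactants: 17 (2S,3S)-3,7,8-tris(benzyloxy)-2-[4-(benzyloxy)phenyl]chroman-4-one
Product: 18 (2S,3R,4R)-3,7,8-tris(benzyloxy)-2-[4-(benzyloxy)phenyl]chroman-4-ol
Conditions: LiBH(s-Bu)3, THF, –78 °C; H2O
Reagents that add atoms: none
Why: Ketone reduction by a bulky trialkylborohydride, which should attack along the equatorial trajectory to avoid the 1,3-diaxial contact with the axial H-2 and give the axial 4-alcohol cis to the equatorial 3-benzyloxy group (2,3-trans-3,4-cis), where small hydrides give the 3,4-trans epimer.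

Step 8
Reactants: 19 (S)-4-benzyl-1,3-oxazolidin-2-one; 5 (benzyloxy)acetyl chloride
Product: 21 (S)-4-benzyl-3-[(benzyloxy)acetyl]-1,3-oxazolidin-2-one, via N-lithio (S)-oxazolidinone 20 (not isolated)
Conditions: n-BuLi, THF, –78 °C; then 5, –78 → 0 °C
Reagents that add atoms: none
Why: N-acylation of the lithiated oxazolidinone, as in step 3, in the enantiomeric series.

Step 9
Reactants: 21 (S)-4-benzyl-3-[(benzyloxy)acetyl]-1,3-oxazolidin-2-one; 8 4-(benzyloxy)benzaldehyde
Product: 23 (S)-4-benzyl-3-[(2S,3R)-2-(benzyloxy)-3-[4-(benzyloxy)phenyl]-3-hydroxypropanoyl]-1,3-oxazolidin-2-one, via Z-dibutylboron enolate 22 (not isolated)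
Conditions: Bu2BOTf, Et3N, CH2Cl2, 0 °C; 8, –78 → 0 °C; pH 7 buffer, MeOH, H2O2
Reagents that add atoms: none
Why: Evans syn aldol reaction as in step 4, the (S)-auxiliary setting the mirror-image (2S,3R) centres that become C3 and C2 of the upper unit.

Step 10
Reactants: 23 (S)-4-benzyl-3-[(2S,3R)-2-(benzyloxy)-3-[4-(benzyloxy)phenyl]-3-hydroxypropanoyl]-1,3-oxazolidin-2-one
Product: 24 (2S,3R)-2-(benzyloxy)-3-[4-(benzyloxy)phenyl]-3-hydroxy-N-methoxy-N-methylpropanamide
Conditions: AlMe3, MeNHOMe·HCl, CH2Cl2, –20 → 0 °C; aq HCl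
Reagents that add atoms: N,O-dimethylhydroxylamine hydrochloride Cl.CNOC
Why: Aluminium amide transamidation to the Weinreb amide, as in step 5.

Step 11
Reactants: 3 1,2-bis(benzyloxy)-4-bromo-3-fluorobenzene; 24 (2S,3R)-2-(benzyloxy)-3-[4-(benzyloxy)phenyl]-3-hydroxy-N-methoxy-N-methylpropanamide
Product: 28 (2S,3R)-2-(benzyloxy)-1-[3,4-bis(benzyloxy)-2-fluorophenyl]-3-[4-(benzyloxy)phenyl]-3-hydroxypropan-1-one, via arylmagnesium chloride 25 (not isolated), via amide chloromagnesium alkoxide 26 (not isolated), via magnesium tetrahedral adduct 27 (not isolated)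
Conditions: 3 (1.5 equiv), i-PrMgCl·LiCl (1.45 equiv), THF, 0 → 23 °C; separately 24, i-PrMgCl·LiCl (1.0 equiv), THF, –20 °C; combine, –20 → 0 °C; cold aq NH4Cl
Reagents that add atoms: none
Why: Bromine–magnesium exchange with i-PrMgCl·LiCl, speeded by the ortho-fluorine and run with the exchange reagent in slight deficit, gives arylmagnesium chloride 25, which acylates the Weinreb amide of the pre-formed magnesium alkoxide 26 and stops at the chelated adduct 27 (Weinreb ketone synthesis); the magnesium aldolate is too weakly nucleophilic to attack the C–F bond and holds both centres of the syn aldol unit, so the open hydroxy ketone should be isolated unchanged at both stereocentres.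

Step 12
Reactants: 28 (2S,3R)-2-(benzyloxy)-1-[3,4-bis(benzyloxy)-2-fluorophenyl]-3-[4-(benzyloxy)phenyl]-3-hydroxypropan-1-one
Product: 30 (2R,3S)-3,7,8-tris(benzyloxy)-2-[4-(benzyloxy)phenyl]chroman-4-one, via ketone lithium alkoxide 29 (not isolated)
Conditions: LiN(SiMe3)2 (1.0 equiv), THF–DMPU, –78 → 0 °C; pH 7 buffer; crude taken on at once
Reagents that add atoms: none
Why: Deprotonation of the hydroxyl gives lithium alkoxide 29, which displaces the ortho-fluoride by addition–elimination (SNAr) activated by the C4 carbonyl, the known closure of 2-fluorophenyl β-hydroxy ketones to chroman-4-ones; neither stereocentre takes part, so the syn aldol unit is carried into the 2,3-cis ketone with retention, and the single equivalent of base ends as lithium fluoride, so that no base able to enolise C3 should remain.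

Step 13
Reactants: 30 (2R,3S)-3,7,8-tris(benzyloxy)-2-[4-(benzyloxy)phenyl]chroman-4-one
Product: 31 (2R,3R,4R)-3,7,8-tris(benzyloxy)-2-[4-(benzyloxy)phenyl]chroman-4-ol
Conditions: NaBH4, MeOH–THF, –20 °C
Reagents that add atoms: none
Why: Borohydride reduction in which hydride should add to the face opposite the axial 3-benzyloxy group to give the all-cis alcohol; the C4 configuration is of no consequence because C4 is ionised in steps 14 and 15.

Step 14
Reactants: 31 (2R,3R,4R)-3,7,8-tris(benzyloxy)-2-[4-(benzyloxy)phenyl]chroman-4-ol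
Product: 32 (2R,3S,4S)-3,7,8-tris(benzyloxy)-2-[4-(benzyloxy)phenyl]-4-(benzylsulfanyl)chromane
Conditions: BnSH, BF3·OEt2 (0.3 equiv), 4 Å MS, CH2Cl2, –78 → –20 °C
Reagents that add atoms: phenylmethanethiol SCc1ccccc1
Why: Lewis-acid thiolysis of the benzylic alcohol (SN1), in which the C4 cation stabilised by the para 7-oxygen is captured by the thiol on the face anti to the 3-benzyloxy group to give the 3,4-trans (4β) thioether.

Step 15
Reactants: 32 (2R,3S,4S)-3,7,8-tris(benzyloxy)-2-[4-(benzyloxy)phenyl]-4-(benzylsulfanyl)chromane; 18 (2S,3R,4R)-3,7,8-tris(benzyloxy)-2-[4-(benzyloxy)phenyl]chroman-4-ol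
Product: 33 octa-O-benzyl ether of the target (benzyl on O3 and O7 and O8 and O4' of each unit; lower 4-hydroxyl free; all centres as in 34)
Conditions: AgBF4, 2,6-di-tert-butyl-4-methylpyridine, 18 (3 equiv), THF, 0 °C, dark
Reagents that add atoms: none
Why: Thiophilic activation of the C4–S bond by AgBF4 regenerates the C4 cation without protic acid, and Friedel–Crafts attack by C6 of 18 (ortho to the 7-benzyloxy group and para to O1) anti to the 3-benzyloxy group should give the 4β→6 bond with 3,4-trans configuration, while the hindered pyridine takes up the acid and protects the 4-hydroxyl of 18.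

Step 16
Reactants: 33 octa-O-benzyl ether of the target
Product: 34 (2R,3R,4S)-2-(4-hydroxyphenyl)-4-[(2S,3R,4R)-3,4,7,8-tetrahydroxy-2-(4-hydroxyphenyl)chroman-6-yl]chromane-3,7,8-triol
Conditions: H2 (1 atm), Pd(OH)2/C, EtOAc–MeOH, 23 °C
Reagents that add atoms: none
Why: Hydrogenolysis of the eight benzyl ethers under neutral conditions, which should leave the interflavanyl bond, the pyran C2–O1 bonds and the lower C4 hydroxyl in place as in related proanthocyanidin deprotections.

**Compound list**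

1 | 3-fluorobenzene-1,2-diol | Oc1cccc(F)c1O | starting material
2 | 1,2-bis(benzyloxy)-3-fluorobenzene | Fc1cccc(OCc2ccccc2)c1OCc1ccccc1 | intermediate
3 | 1,2-bis(benzyloxy)-4-bromo-3-fluorobenzene | Fc1c(Br)ccc(OCc2ccccc2)c1OCc1ccccc1 | intermediate
4 | (R)-4-benzyl-1,3-oxazolidin-2-one | O=C1OC[C@@H](Cc2ccccc2)N1 | starting material
5 | (benzyloxy)acetyl chloride | ClC(=O)COCc1ccccc1 | starting material
6 | N-lithio derivative of 4 | O=C1OC[C@@H](Cc2ccccc2)N1[Li] | intermediate (not isolated)
7 | (R)-4-benzyl-3-[(benzyloxy)acetyl]-1,3-oxazolidin-2-one | O=C1OC[C@@H](Cc2ccccc2)N1C(=O)COCc1ccccc1 | intermediate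
8 | 4-(benzyloxy)benzaldehyde | O=Cc1ccc(OCc2ccccc2)cc1 | starting material
9 | Z-dibutylboron enolate of 7 | CCCCB(CCCC)O/C(=C\OCc1ccccc1)N1C(=O)OC[C@H]1Cc1ccccc1 | intermediate (not isolated)
10 | (R)-4-benzyl-3-[(2R,3S)-2-(benzyloxy)-3-[4-(benzyloxy)phenyl]-3-hydroxypropanoyl]-1,3-oxazolidin-2-one | O[C@@H](c1ccc(OCc2ccccc2)cc1)[C@@H](OCc1ccccc1)C(=O)N1C(=O)OC[C@H]1Cc1ccccc1 | intermediate
11 | (2R,3S)-2-(benzyloxy)-3-[4-(benzyloxy)phenyl]-3-hydroxy-N-methoxy-N-methylpropanamide | O[C@@H](c1ccc(OCc2ccccc2)cc1)[C@@H](OCc1ccccc1)C(=O)N(C)OC | intermediate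
12 | [3,4-bis(benzyloxy)-2-fluorophenyl]lithium | [Li]c1ccc(OCc2ccccc2)c(OCc2ccccc2)c1F | intermediate (not isolated)
13 | lithium alkoxide of 11 | [Li]O[C@@H](c1ccc(OCc2ccccc2)cc1)[C@@H](OCc1ccccc1)C(=O)N(C)OC | intermediate (not isolated)
14 | dilithium salt of the tetrahedral adduct of 12 to 11 (hemiaminal carbon undefined) | [Li]O[C@@H](c1ccc(OCc2ccccc2)cc1)[C@@H](OCc1ccccc1)C(O[Li])(N(C)OC)c1ccc(OCc2ccccc2)c(OCc2ccccc2)c1F | intermediate (not isolated)
15 | lithium alkoxide of (2R,3S)-2-(benzyloxy)-1-[3,4-bis(benzyloxy)-2-fluorophenyl]-3-[4-(benzyloxy)phenyl]-3-hydroxypropan-1-one | [Li]O[C@@H](c1ccc(OCc2ccccc2)cc1)[C@@H](OCc1ccccc1)C(=O)c1ccc(OCc2ccccc2)c(OCc2ccccc2)c1F | intermediate (not isolated)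
16 | (2S,3R)-3,7,8-tris(benzyloxy)-2-[4-(benzyloxy)phenyl]chroman-4-one (2,3-cis) | c1ccccc1COc1ccc2c(c1OCc1ccccc1)O[C@@H](c1ccc(OCc3ccccc3)cc1)[C@@H](OCc1ccccc1)C2=O | intermediate (not isolated)
17 | (2S,3S)-3,7,8-tris(benzyloxy)-2-[4-(benzyloxy)phenyl]chroman-4-one (2,3-trans) | c1ccccc1COc1ccc2c(c1OCc1ccccc1)O[C@@H](c1ccc(OCc3ccccc3)cc1)[C@H](OCc1ccccc1)C2=O | intermediate
18 | (2S,3R,4R)-3,7,8-tris(benzyloxy)-2-[4-(benzyloxy)phenyl]chroman-4-ol | c1ccccc1COc1ccc2c(c1OCc1ccccc1)O[C@@H](c1ccc(OCc3ccccc3)cc1)[C@H](OCc1ccccc1)[C@@H]2O | intermediate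
19 | (S)-4-benzyl-1,3-oxazolidin-2-one | O=C1OC[C@H](Cc2ccccc2)N1 | starting material
20 | N-lithio derivative of 19 | O=C1OC[C@H](Cc2ccccc2)N1[Li] | intermediate (not isolated)
21 | (S)-4-benzyl-3-[(benzyloxy)acetyl]-1,3-oxazolidin-2-one | O=C1OC[C@H](Cc2ccccc2)N1C(=O)COCc1ccccc1 | intermediate
22 | Z-dibutylboron enolate of 21 | CCCCB(CCCC)O/C(=C\OCc1ccccc1)N1C(=O)OC[C@@H]1Cc1ccccc1 | intermediate (not isolated)
23 | (S)-4-benzyl-3-[(2S,3R)-2-(benzyloxy)-3-[4-(benzyloxy)phenyl]-3-hydroxypropanoyl]-1,3-oxazolidin-2-one | O[C@H](c1ccc(OCc2ccccc2)cc1)[C@H](OCc1ccccc1)C(=O)N1C(=O)OC[C@@H]1Cc1ccccc1 | intermediate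
24 | (2S,3R)-2-(benzyloxy)-3-[4-(benzyloxy)phenyl]-3-hydroxy-N-methoxy-N-methylpropanamide | O[C@H](c1ccc(OCc2ccccc2)cc1)[C@H](OCc1ccccc1)C(=O)N(C)OC | intermediate
25 | [3,4-bis(benzyloxy)-2-fluorophenyl]magnesium chloride | Cl[Mg]c1ccc(OCc2ccccc2)c(OCc2ccccc2)c1F | intermediate (not isolated)
26 | chloromagnesium alkoxide of 24 | Cl[Mg]O[C@H](c1ccc(OCc2ccccc2)cc1)[C@H](OCc1ccccc1)C(=O)N(C)OC | intermediate (not isolated)
27 | bis(chloromagnesium) salt of the tetrahedral adduct of 25 to 24 (hemiaminal carbon undefined) | Cl[Mg]O[C@H](c1ccc(OCc2ccccc2)cc1)[C@H](OCc1ccccc1)C(O[Mg]Cl)(N(C)OC)c1ccc(OCc2ccccc2)c(OCc2ccccc2)c1F | intermediate (not isolated)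
28 | (2S,3R)-2-(benzyloxy)-1-[3,4-bis(benzyloxy)-2-fluorophenyl]-3-[4-(benzyloxy)phenyl]-3-hydroxypropan-1-one | O[C@H](c1ccc(OCc2ccccc2)cc1)[C@H](OCc1ccccc1)C(=O)c1ccc(OCc2ccccc2)c(OCc2ccccc2)c1F | intermediate
29 | lithium alkoxide of 28 | [Li]O[C@H](c1ccc(OCc2ccccc2)cc1)[C@H](OCc1ccccc1)C(=O)c1ccc(OCc2ccccc2)c(OCc2ccccc2)c1F | intermediate (not isolated)
30 | (2R,3S)-3,7,8-tris(benzyloxy)-2-[4-(benzyloxy)phenyl]chroman-4-one (2,3-cis) | c1ccccc1COc1ccc2c(c1OCc1ccccc1)O[C@H](c1ccc(OCc3ccccc3)cc1)[C@H](OCc1ccccc1)C2=O | intermediate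
31 | (2R,3R,4R)-3,7,8-tris(benzyloxy)-2-[4-(benzyloxy)phenyl]chroman-4-ol | c1ccccc1COc1ccc2c(c1OCc1ccccc1)O[C@H](c1ccc(OCc3ccccc3)cc1)[C@H](OCc1ccccc1)[C@@H]2O | intermediate
32 | (2R,3S,4S)-3,7,8-tris(benzyloxy)-2-[4-(benzyloxy)phenyl]-4-(benzylsulfanyl)chromane | c1ccccc1COc1ccc2c(c1OCc1ccccc1)O[C@H](c1ccc(OCc3ccccc3)cc1)[C@H](OCc1ccccc1)[C@H]2SCc1ccccc1 | intermediate
33 | octa-O-benzyl ether of 34 (upper unit 2,3-cis-3,4-trans, linked 4β→6 to the lower 2,3-trans-3,4-cis unit; lower 4-OH free) | c1ccccc1COc1ccc2c(c1OCc1ccccc1)O[C@H](c1ccc(OCc3ccccc3)cc1)[C@H](OCc1ccccc1)[C@H]2c1cc2c(c(OCc3ccccc3)c1OCc1ccccc1)O[C@@H](c1ccc(OCc3ccccc3)cc1)[C@H](OCc1ccccc1)[C@@H]2O | intermediate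
34 | (2R,3R,4S)-2-(4-hydroxyphenyl)-4-[(2S,3R,4R)-3,4,7,8-tetrahydroxy-2-(4-hydroxyphenyl)chroman-6-yl]chromane-3,7,8-triol | Oc1ccc([C@H]2Oc3c(ccc(O)c3O)[C@H](c3cc4c(c(O)c3O)O[C@@H](c3ccc(O)cc3)[C@H](O)[C@@H]4O)[C@H]2O)cc1 | target

**Step count**

Total steps: 16. Longest linear sequence: 9 steps (steps 8 to 16).

**Steps most likely to fail**

Step 6. The process at risk is retro-aldol cleavage of lithium aldolate 15 before the ring closes, or ring opening of the ketone enolate during the C3 equilibration; either would erode the configuration at C2. The fallback sets out from 24, the upper-series amide, whose carbinol carbon has the configuration needed for a closure with inversion, and comes back at 17. Commercial 1,2,3-tris(benzyloxy)benzene is brominated with NBS to 1,2,3-tris(benzyloxy)-4-bromobenzene F1, which n-BuLi (THF, –78 °C) converts into [2,3,4-tris(benzyloxy)phenyl]lithium F2. Addition of 24 to two equivalents of this reagent gives, after a cold aqueous quench, the hydroxy ketone (2S,3R)-2-(benzyloxy)-3-[4-(benzyloxy)phenyl]-3-hydroxy-1-[2,3,4-tris(benzyloxy)phenyl]propan-1-one F3. MgBr2·OEt2 removes only the benzyl group ortho to the carbonyl to give the phenol (2S,3R)-2-(benzyloxy)-1-[3,4-bis(benzyloxy)-2-hydroxyphenyl]-3-[4-(benzyloxy)phenyl]-3-hydroxypropan-1-one F4. A Mitsunobu cyclisation (PPh3, DIAD, THF) then forms the O1–C2 bond with inversion at C2, without base and without an aldolate, which should give the 2,3-trans ketone 17 directly.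

Step 12. The process at risk is epimerisation at C3 toward the more stable trans ketone, by proton transfer within alkoxide 29 before the ring closes or by adventitious base after it. The fallback sets out from 28 and comes back at 30. 28 is cyclised under equilibrating conditions (K2CO3, DMF, 23 °C), so that the trans ketone (2R,3R)-3,7,8-tris(benzyloxy)-2-[4-(benzyloxy)phenyl]chroman-4-one F5 is formed on purpose. LiN(SiMe3)2 (THF, –78 °C) converts it into the enolate lithium (2R)-3,7,8-tris(benzyloxy)-2-[4-(benzyloxy)phenyl]-2H-chromen-4-olate F6, which is protonated with 2,6-di-tert-butylphenol. Allylic strain between the 3-benzyloxy group and the 2-aryl group should hold the aryl group pseudo-axial, so the proton arrives anti to it and the contra-thermodynamic cis ketone 30 is returned, to be reduced at once as in step 13.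

Step 15. The process at risk is self-condensation of the cation from 32 at C6 of a second molecule of 32, whose ring A is as nucleophilic as that of 18, together with O-alkylation of the free 4-hydroxyl of 18. The fallback sets out from 31 and comes back at 34. Ring A of the electrophile is capped: NBS brominates 31 at C6 to give the 6-bromo derivative of 31 F7. Thiolysis as in step 14 gives the 6-bromo derivative of 32 F8, and coupling with 18 as in step 15 gives the 6-bromo derivative of 33 F9 (bromine on C6 of the upper unit). The hydrogenolysis of step 16, run with Et3N, should remove the bromine along with the benzyl groups to give 34.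

Further compounds
F1 | step 6 | 1,2,3-tris(benzyloxy)-4-bromobenzene | Brc1ccc(OCc2ccccc2)c(OCc2ccccc2)c1OCc1ccccc1
F2 | step 6 | [2,3,4-tris(benzyloxy)phenyl]lithium | [Li]c1ccc(OCc2ccccc2)c(OCc2ccccc2)c1OCc1ccccc1
F3 | step 6 | (2S,3R)-2-(benzyloxy)-3-[4-(benzyloxy)phenyl]-3-hydroxy-1-[2,3,4-tris(benzyloxy)phenyl]propan-1-one | O[C@H](c1ccc(OCc2ccccc2)cc1)[C@H](OCc1ccccc1)C(=O)c1ccc(OCc2ccccc2)c(OCc2ccccc2)c1OCc1ccccc1
F4 | step 6 | (2S,3R)-2-(benzyloxy)-1-[3,4-bis(benzyloxy)-2-hydroxyphenyl]-3-[4-(benzyloxy)phenyl]-3-hydroxypropan-1-one | O[C@H](c1ccc(OCc2ccccc2)cc1)[C@H](OCc1ccccc1)C(=O)c1ccc(OCc2ccccc2)c(OCc2ccccc2)c1O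
F5 | step 12 | (2R,3R)-3,7,8-tris(benzyloxy)-2-[4-(benzyloxy)phenyl]chroman-4-one | c1ccccc1COc1ccc2c(c1OCc1ccccc1)O[C@H](c1ccc(OCc3ccccc3)cc1)[C@@H](OCc1ccccc1)C2=O
F6 | step 12 | lithium (2R)-3,7,8-tris(benzyloxy)-2-[4-(benzyloxy)phenyl]-2H-chromen-4-olate | c1ccccc1COc1ccc2c(c1OCc1ccccc1)O[C@H](c1ccc(OCc3ccccc3)cc1)C(OCc1ccccc1)=C2O[Li]
F7 | step 15 | 6-bromo derivative of 31 | c1ccccc1COc1c(Br)cc2c(c1OCc1ccccc1)O[C@H](c1ccc(OCc3ccccc3)cc1)[C@H](OCc1ccccc1)[C@@H]2O
F8 | step 15 | 6-bromo derivative of 32 | c1ccccc1COc1c(Br)cc2c(c1OCc1ccccc1)O[C@H](c1ccc(OCc3ccccc3)cc1)[C@H](OCc1ccccc1)[C@H]2SCc1ccccc1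
F9 | step 15 | 6-bromo derivative of 33 (bromine on C6 of the upper unit) | c1ccccc1COc1c(Br)cc2c(c1OCc1ccccc1)O[C@H](c1ccc(OCc3ccccc3)cc1)[C@H](OCc1ccccc1)[C@H]2c1cc2c(c(OCc3ccccc3)c1OCc1ccccc1)O[C@@H](c1ccc(OCc3ccccc3)cc1)[C@H](OCc1ccccc1)[C@@H]2O
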